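**Plan**
- Enabling feature: ring A carries oxygen on C5, C7 and C8a and the C4 acyl carbon on C4a. It is therefore an acylphloroglucinol, the ring that a Claisen fold of a 3,5,7-trioxo ester delivers, and this allows C4a–C5 to be cut.
- Cuts, in retrosynthetic order: the two MOM ethers on ring B; O1–C2 (ring C); C4a–C5 (ring A, back to a 4-hydroxy-2-pyranone that masks the carbonyls of future C5 and C8a); C2–C3; C4–C4a; on ring B, C1′–C2 and C3′–prenyl.
- Forward: ring B is made from resorcinol by two ortho-lithiations (steps 1–3). Triacetic acid lactone supplies C4a and C5–C8a and is acylated with the C3/C4 unit that already carries the C3 prenyl group (step 5). The chain is then aroylated at C3 (step 6).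
- Ring A closes in step 7, ring C in step 8, and the MOM groups are removed in step 9.
- Stereochemistry: the target has no stereocentre. The prenyl-bearing methine of 14, 16 and 17 is racemic and enolisable and ends as sp2 C3.

Key step: step 7

Remark on the chemistry: the 1,3-diketones 14 and 16 are drawn as keto tautomers although both should be largely enolised, and 16 may sit in ring–chain equilibrium with hemiketal 17; any such mixture is carried into step 8 with the same outcome.

**Route**

Step 1
Reactants: 1 resorcinol
Product: 2 1,3-bis(methoxymethoxy)benzene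
Conditions: NaH (2.4 equiv), MOMCl (2.3 equiv), DMF, 0 °C → rt
Reagents that add atoms: chloromethyl methyl ether (MOMCl), COCCl
Why: Double Williamson-type O-alkylation of the bis-phenoxide by the reactive α-chloro ether should be clean, and the MOM acetal is chosen because it directs both later lithiations and is inert to LiN(i-Pr)2 and Mg(OMe)2.

Step 2
Reactants: 2 1,3-bis(methoxymethoxy)benzene; 3 prenyl bromide (1-bromo-3-methylbut-2-ene)
Product: 5 1,3-bis(methoxymethoxy)-2-(3-methylbut-2-en-1-yl)benzene, via aryllithium 4 (not isolated)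
Conditions: n-BuLi (1.1 equiv), THF, 0 °C → rt; CuI (10 mol%), then 3, −78 °C → rt
Reagents that add atoms: none
Why: Directed ortho-metalation should remove the ring proton flanked by both OMOM groups, and the aryllithium, relayed through a catalytic arylcopper species, should displace bromide at the primary carbon of 3 in an SN2 allylic alkylation.

Step 3
Reactants: 5 1,3-bis(methoxymethoxy)-2-(3-methylbut-2-en-1-yl)benzene
Product: 7 N-methoxy-N-methyl-2,4-bis(methoxymethoxy)-3-(3-methylbut-2-en-1-yl)benzamide, via aryllithium 6 (not isolated)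
Conditions: s-BuLi (1.2 equiv), TMEDA, THF, −78 °C; then added to ClC(O)N(OMe)Me (1.5 equiv), THF, −78 °C → rt
Reagents that add atoms: N-methoxy-N-methylcarbamoyl chloride, CON(C)C(=O)Cl
Why: A second directed ortho-metalation can only occur next to one OMOM group (C4 and C6 of 5 are equivalent), the low temperature favouring kinetic ring lithiation over removal of the benzylic-allylic protons, and inverse addition to the carbamoyl chloride should give the N-methoxy-N-methylamide in one operation.

Step 4
Reactants: 8 5-methylhex-4-enoic acid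
Product: 9 N-methoxy-N,5-dimethylhex-4-enamide
Conditions: CDI (1.1 equiv), CH2Cl2, rt; then MeNH(OMe)·HCl (1.2 equiv), rt
Reagents that add atoms: N,O-dimethylhydroxylamine hydrochloride, CNOC.Cl
Why: Activation of the acid as its acyl imidazolide followed by aminolysis is a routine amide coupling that should leave the trisubstituted alkene untouched.

Step 5
Reactants: 10 triacetic acid lactone (4-hydroxy-6-methyl-2H-pyran-2-one); 9 N-methoxy-N,5-dimethylhex-4-enamide
Product: 12 4-hydroxy-6-(6-methyl-2-oxohept-5-en-1-yl)-2H-pyran-2-one, via dilithio dianion 11 (not isolated)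
Conditions: LiN(i-Pr)2 (2.2 equiv), THF–DMPU, −78 → −40 °C; then 9 (0.8 equiv), −78 → 0 °C; aq. HCl
Reagents that add atoms: none
Why: The dianion of 10 should react at its exocyclic carbanion, the last-formed and most nucleophilic site, and C-acylation by an N-methoxy-N-methylamide (Weinreb ketone synthesis) stops at the chelated tetrahedral adduct, so the more acidic keto-pyranone appears only on quench.

Step 6
Reactants: 12 4-hydroxy-6-(6-methyl-2-oxohept-5-en-1-yl)-2H-pyran-2-one; 7 N-methoxy-N-methyl-2,4-bis(methoxymethoxy)-3-(3-methylbut-2-en-1-yl)benzamide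
Product: 14 6-{4-[2,4-bis(methoxymethoxy)-3-(3-methylbut-2-en-1-yl)phenyl]-3-(3-methylbut-2-en-1-yl)-2,4-dioxobutyl}-4-hydroxy-2H-pyran-2-one, via trilithio trianion 13 (not isolated)
Conditions: LiN(i-Pr)2 (3.3 equiv), THF, −78 → 0 °C; then 7 (0.9 equiv), −78 → 0 °C; AcOH quench
Reagents that add atoms: none
Why: Three equivalents of base should ionise the 4-OH, the doubly activated methylene at C6 of the pyranone and finally the α′-methylene, and this terminal, least stabilised carbanion should attack amide 7 (terminal C-acylation of a 1,3-dicarbonyl polyanion), the stable tetrahedral adduct preventing proton transfer from product to unreacted trianion.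

Step 7
Reactants: 14 6-{4-[2,4-bis(methoxymethoxy)-3-(3-methylbut-2-en-1-yl)phenyl]-3-(3-methylbut-2-en-1-yl)-2,4-dioxobutyl}-4-hydroxy-2H-pyran-2-one
Product: 16 1-[2,4-bis(methoxymethoxy)-3-(3-methylbut-2-en-1-yl)phenyl]-2-(3-methylbut-2-en-1-yl)-3-(2,4,6-trihydroxyphenyl)propane-1,3-dione, via tetraoxo ester chelate 15 (not isolated)
Conditions: Mg(OMe)2 (8 equiv), MeOH, reflux; then cold aq. AcOH to pH 5
Reagents that add atoms: none
Why: Methoxide should open the lactone of 14 at its carbonyl to the magnesium chelate of methyl tetraoxo ester 15, whose C6 methylene (between the C5 and C7 ketones, the future C4a) adds to the C1 ester carbonyl (future C5) and expels methoxide, after which the cyclohexane-1,3,5-trione enolises to the aromatic acylphloroglucinol 16. The closest known reaction type is the Mg(OMe)2-mediated ring opening and Claisen recyclisation of 6-(2-oxoalkyl)-4-hydroxy-2-pyranones, and of open-chain 3,5,7-trioxo esters, to acylphloroglucinols. Ring A is closed by a 6-exo-trig Claisen (Dieckmann-type) C-acylation that forms the C4a–C5 bond. No stereocentre is created, and the racemic prenyl-bearing methine should sit throughout as a magnesium diketonate, which also shields the C7/C9 diketone from retro-Claisen methanolysis. The selectivity needed is Claisen over aldol folding: divalent magnesium bridges the β-dicarbonyl units, activating the ester terminus and holding the C6 nucleophile beside it, whereas the C2-to-C7 aldol that would give a resorcylate is the mode of unchelated alkali-metal enolates in water. Within the substrate, the C9 ketone is an ortho-substituted aryl ketone locked in the C7/C9 chelate and so a poor acceptor for C4, and an aldol from the prenyl-bearing C8 would create a quaternary carbon that cannot aromatise and should revert.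

Step 8
Reactants: 16 1-[2,4-bis(methoxymethoxy)-3-(3-methylbut-2-en-1-yl)phenyl]-2-(3-methylbut-2-en-1-yl)-3-(2,4,6-trihydroxyphenyl)propane-1,3-dione
Product: 18 2-[2,4-bis(methoxymethoxy)-3-(3-methylbut-2-en-1-yl)phenyl]-5,7-dihydroxy-3-(3-methylbut-2-en-1-yl)-4H-chromen-4-one, via cyclic hemiketal 17 (not isolated)
Conditions: PPTS (20 mol%), 4 Å MS, toluene, 70 °C
Reagents that add atoms: none
Why: An ortho-hydroxyl of ring A should add to the aryl ketone (6-exo-trig) to give hemiketal 17, whose C2–OH ionises under very weak acid because the cation is stabilised by the ring oxygen and the 2,4-dialkoxyphenyl group, so loss of H-3 completes the cyclodehydration of a 2-hydroxyaryl 1,3-diketone to the chromone under aprotic conditions in which the MOM acetals have no nucleophile to transfer to.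

Step 9
Reactants: 18 2-[2,4-bis(methoxymethoxy)-3-(3-methylbut-2-en-1-yl)phenyl]-5,7-dihydroxy-3-(3-methylbut-2-en-1-yl)-4H-chromen-4-one
Product: 19 kuwanon T
Conditions: 3 M aq. HCl, MeOH, 40 °C
Reagents that add atoms: none
Why: Acid-catalysed transacetalisation to methanol cleaves aryl MOM ethers through the methoxymethyl oxocarbenium ion, and dilute acid near room temperature is the usual way to do this on prenylated phenols without hydrating the alkenes or closing chroman rings.

**Compound list**

1 | resorcinol (benzene-1,3-diol) | Oc1cccc(O)c1 | starting material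
2 | 1,3-bis(methoxymethoxy)benzene | COCOc1cccc(OCOC)c1 | intermediate
3 | prenyl bromide (1-bromo-3-methylbut-2-ene) | CC(C)=CCBr | starting material
4 | [2,6-bis(methoxymethoxy)phenyl]lithium (formed in the flask) | [Li]c1c(OCOC)cccc1OCOC | intermediate
5 | 1,3-bis(methoxymethoxy)-2-(3-methylbut-2-en-1-yl)benzene | CC(C)=CCc1c(OCOC)cccc1OCOC | intermediate
6 | [2,4-bis(methoxymethoxy)-3-(3-methylbut-2-en-1-yl)phenyl]lithium (formed in the flask) | [Li]c1ccc(OCOC)c(CC=C(C)C)c1OCOC | intermediate
7 | N-methoxy-N-methyl-2,4-bis(methoxymethoxy)-3-(3-methylbut-2-en-1-yl)benzamide | CON(C)C(=O)c1ccc(OCOC)c(CC=C(C)C)c1OCOC | intermediate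
8 | 5-methylhex-4-enoic acid | CC(C)=CCCC(=O)O | starting material
9 | N-methoxy-N,5-dimethylhex-4-enamide | CC(C)=CCCC(=O)N(C)OC | intermediate
10 | triacetic acid lactone (4-hydroxy-6-methyl-2H-pyran-2-one) | Cc1cc(O)cc(=O)o1 | starting material
11 | dilithium salt of the O,C-dianion of 10 (formed in the flask) | [Li+].[Li+].[CH2-]C1=CC([O-])=CC(=O)O1 | intermediate
12 | 4-hydroxy-6-(6-methyl-2-oxohept-5-en-1-yl)-2H-pyran-2-one | CC(C)=CCCC(=O)Cc1cc(O)cc(=O)o1 | intermediate
13 | trilithium salt of the trianion of 12 (formed in the flask) | [Li+].[Li+].[Li+].CC(C)=CC[CH-]C(=O)[CH-]C1=CC([O-])=CC(=O)O1 | intermediate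
14 | 6-{4-[2,4-bis(methoxymethoxy)-3-(3-methylbut-2-en-1-yl)phenyl]-3-(3-methylbut-2-en-1-yl)-2,4-dioxobutyl}-4-hydroxy-2H-pyran-2-one (racemic, enolisable methine) | CC(C)=CCC(C(=O)Cc1cc(O)cc(=O)o1)C(=O)c1ccc(OCOC)c(CC=C(C)C)c1OCOC | intermediate
15 | methyl 9-[2,4-bis(methoxymethoxy)-3-(3-methylbut-2-en-1-yl)phenyl]-8-(3-methylbut-2-en-1-yl)-3,5,7,9-tetraoxononanoate (present as its magnesium chelate, neutral keto form drawn; formed in the flask) | COC(=O)CC(=O)CC(=O)CC(=O)C(CC=C(C)C)C(=O)c1ccc(OCOC)c(CC=C(C)C)c1OCOC | intermediate
16 | 1-[2,4-bis(methoxymethoxy)-3-(3-methylbut-2-en-1-yl)phenyl]-2-(3-methylbut-2-en-1-yl)-3-(2,4,6-trihydroxyphenyl)propane-1,3-dione (racemic, enolisable methine) | CC(C)=CCC(C(=O)c1c(O)cc(O)cc1O)C(=O)c1ccc(OCOC)c(CC=C(C)C)c1OCOC | intermediate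
17 | 2-[2,4-bis(methoxymethoxy)-3-(3-methylbut-2-en-1-yl)phenyl]-2,5,7-trihydroxy-3-(3-methylbut-2-en-1-yl)chroman-4-one (racemic diastereomer mixture; formed in the flask) | CC(C)=CCC1C(=O)c2c(O)cc(O)cc2OC1(O)c1ccc(OCOC)c(CC=C(C)C)c1OCOC | intermediate
18 | 2-[2,4-bis(methoxymethoxy)-3-(3-methylbut-2-en-1-yl)phenyl]-5,7-dihydroxy-3-(3-methylbut-2-en-1-yl)-4H-chromen-4-one | COCOc1ccc(-c2oc3cc(O)cc(O)c3c(=O)c2CC=C(C)C)c(OCOC)c1CC=C(C)C | intermediate
19 | kuwanon T, 2-[2,4-dihydroxy-3-(3-methylbut-2-en-1-yl)phenyl]-5,7-dihydroxy-3-(3-methylbut-2-en-1-yl)-4H-chromen-4-one | CC(C)=CCc1c(O)ccc(-c2oc3cc(O)cc(O)c3c(=O)c2CC=C(C)C)c1O | target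

**Step count and risks**

Total step count: 9. Longest linear sequence: 7 steps (1, 2, 3, 6, 7, 8, 9, from resorcinol); the pyranone branch (4, 5) joins at step 6.

Steps most likely to fail:

1. Step 7. Aldol folding or retro-Claisen cleavage may outrun the Claisen closure, because the second diketone adds enolisable and electrophilic sites that the simple precedents lack. The fallback sets out from 12 and keeps the same ring-A disconnection but reverses the order of folding and aroylation. Treatment of 12 with Mg(OMe)2 in MeOH at reflux, the recyclisation in its simplest precedented form, should pass through the chelated methyl 11-methyl-3,5,7-trioxododec-10-enoate F1 and give 6-methyl-1-(2,4,6-trihydroxyphenyl)hept-5-en-1-one F2. Deprotonation of F2 with LiN(SiMe3)2 (4.5 equiv, THF, −78 → −10 °C) should give its tetralithium salt F3, which is C-acylated with amide 7, the known aroylation of polylithiated polyhydroxyaryl ketones. Mild acid work-up comes back to the route at 16.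

2. Step 6. Bond formation between a secondary carbanion and an ortho-substituted amide may be slow, so that proton transfer and decay of the trianion take over. The fallback sets out from 5 and replaces acylation by aldol addition and oxidation. Lithiation of 5 as in step 3 and quenching of aryllithium 6 with DMF should give 2,4-bis(methoxymethoxy)-3-(3-methylbut-2-en-1-yl)benzaldehyde F4. Addition of F4 to trianion 13 at −78 °C, an aldol addition that is fast even for hindered partners, should give 6-{4-[2,4-bis(methoxymethoxy)-3-(3-methylbut-2-en-1-yl)phenyl]-4-hydroxy-3-(3-methylbut-2-en-1-yl)-2-oxobutyl}-4-hydroxy-2H-pyran-2-one F5 as a diastereomer mixture. Oxidation of the electron-rich benzylic alcohol with activated MnO2 in CH2Cl2 comes back to the route at 14.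

3. Step 8. The chelated 2′-MOM group may be lost before ring closure, which would allow closure from ring B, and the enol oxygen may add to the prenyl alkene under acid. Loss of MOM after ring closure would be harmless. The fallback sets out from 16 and gives up protecting-group differentiation in favour of substrate bias. Exposure of 16 to 3 M HCl in MeOH at 40–50 °C should first cleave both MOM ethers to 1-[2,4-dihydroxy-3-(3-methylbut-2-en-1-yl)phenyl]-2-(3-methylbut-2-en-1-yl)-3-(2,4,6-trihydroxyphenyl)propane-1,3-dione F6 in the flask. Ring A offers two equivalent ortho-hydroxyls and its closure gains the C5–OH to C4=O hydrogen bond, whereas closure from the ring-B 2′-OH must attack the doubly chelated carbonyl next to the phloroglucinol. Closure should therefore proceed through 2-[2,4-dihydroxy-3-(3-methylbut-2-en-1-yl)phenyl]-2,5,7-trihydroxy-3-(3-methylbut-2-en-1-yl)chroman-4-one F7, and dehydration in the same pot comes back to the route at 19.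

**Further compounds**

F1 | step 7 | methyl 11-methyl-3,5,7-trioxododec-10-enoate (magnesium chelate, neutral keto form drawn; formed in the flask) | COC(=O)CC(=O)CC(=O)CC(=O)CCC=C(C)C
F2 | step 7 | 6-methyl-1-(2,4,6-trihydroxyphenyl)hept-5-en-1-one | CC(C)=CCCC(=O)c1c(O)cc(O)cc1O
F3 | step 7 | tetralithium salt of F2 (tris-phenoxide enolate; formed in the flask) | [Li+].[Li+].[Li+].[Li+].CC(C)=CC[CH-]C(=O)c1c([O-])cc([O-])cc1[O-]
F4 | step 6 | 2,4-bis(methoxymethoxy)-3-(3-methylbut-2-en-1-yl)benzaldehyde | COCOc1ccc(C=O)c(OCOC)c1CC=C(C)C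
F5 | step 6 | 6-{4-[2,4-bis(methoxymethoxy)-3-(3-methylbut-2-en-1-yl)phenyl]-4-hydroxy-3-(3-methylbut-2-en-1-yl)-2-oxobutyl}-4-hydroxy-2H-pyran-2-one (racemic diastereomer mixture) | CC(C)=CCC(C(=O)Cc1cc(O)cc(=O)o1)C(O)c1ccc(OCOC)c(CC=C(C)C)c1OCOC
F6 | step 8 | 1-[2,4-dihydroxy-3-(3-methylbut-2-en-1-yl)phenyl]-2-(3-methylbut-2-en-1-yl)-3-(2,4,6-trihydroxyphenyl)propane-1,3-dione (racemic; formed in the flask) | CC(C)=CCC(C(=O)c1c(O)cc(O)cc1O)C(=O)c1ccc(O)c(CC=C(C)C)c1O
F7 | step 8 | 2-[2,4-dihydroxy-3-(3-methylbut-2-en-1-yl)phenyl]-2,5,7-trihydroxy-3-(3-methylbut-2-en-1-yl)chroman-4-one (racemic diastereomer mixture; formed in the flask) | CC(C)=CCC1C(=O)c2c(O)cc(O)cc2OC1(O)c1ccc(O)c(CC=C(C)C)c1O
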